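**Retrosynthetic overview**
1. Aspergimarin B is traced back to its tribenzyl derivative (two aryl benzyl ethers, one benzyl ester), so one hydrogenolysis ends the route.
2. The key disconnection is C3–C1' (isochromanone numbering, side chain C1'–C5'). It is made by a nickel hydride catalysed, enantioconvergent coupling of a racemic 3-bromoisochroman-1-one with the terminal olefin of benzyl (S)-pent-4-en-2-yl succinate, which already carries C4' and the succinate.
3. Enabling feature: C3 of lactone ring B bears O2, and O2 is acylated by C1(=O) on C8a of benzene ring A. A C3–Br derivative is therefore a 1-bromoalkyl ester. Its homolysis gives a planar C3 alpha-acyloxy radical flanked only by C4H2 and H, and a chiral nickel catalyst funnels both enantiomers through it into (3R).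
4. The bromide comes from the lactol, the lactol from 5,8-bis(benzyloxy)isocoumarin, and that from 2,5-bis(benzyloxy)benzoic acid plus vinylene carbonate (C–H vinylene annulation).
5. Ring order: ring A is bought as gentisic acid. Ring B is the only ring made (step 2) and is in place before the key step.

Key step: step 6

Assumption: the route is written for the bis(oxazoline) enantiomer that delivers (3R). Both enantiomers of the ligand are equally available.

**Step 1**
Reactants: 1 2,5-dihydroxybenzoic acid (gentisic acid)
Product: 3 2,5-bis(benzyloxy)benzoic acid, via benzyl 2,5-bis(benzyloxy)benzoate 2 (not isolated)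
Conditions: BnBr (3.5 equiv), K2CO3, DMF, 60 °C, N2; then aq NaOH, MeOH, 60 °C, same flask; then aq HCl
Reagents that add atoms: benzyl bromide BrCc1ccccc1; sodium hydroxide [Na+].[OH-]
Why: Williamson-type O-alkylation of all three acidic OH groups followed by in-flask saponification of the only ester is routine, aryl benzyl ethers are inert to hydroxide, and no stereocentre is involved.

**Step 2**
Reactants: 3 2,5-bis(benzyloxy)benzoic acid; 4 vinylene carbonate
Product: 5 5,8-bis(benzyloxy)-1H-isochromen-1-one (5,8-bis(benzyloxy)isocoumarin)
Conditions: [Cp*Rh(MeCN)3](SbF6)2 (5 mol %), 4 (3 equiv), DCE, 100 °C, sealed tube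
Reagents that add atoms: none
Why: Carboxylate-directed C–H activation by trivalent rhodium at the only free ortho position, insertion of vinylene carbonate and decarboxylative beta-oxygen elimination/cyclisation (the redox-neutral C–H vinylene annulation of benzoic acids) should build ring B as the 3,4-unsubstituted isocoumarin.

**Step 3**
Reactants: 5 5,8-bis(benzyloxy)-1H-isochromen-1-one
Product: 6 rac-5,8-bis(benzyloxy)-3-hydroxyisochroman-1-one (lactol, ring–chain tautomer of 3,6-bis(benzyloxy)-2-(2-oxoethyl)benzoic acid)
Conditions: KOH (2 equiv), THF/H2O, 0 °C; then cold 1 M HCl to pH 3, extraction at 0 °C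
Reagents that add atoms: potassium hydroxide [K+].[OH-]
Why: Saponification of the enol lactone gives the carboxylate/enolate, which on cold acidification ketonises to the arylacetaldehyde and closes to the six-membered lactol, placing the oxygen leaving group unambiguously at C3 as a racemic, labile centre of no consequence.

**Step 4**
Reactants: 6 rac-5,8-bis(benzyloxy)-3-hydroxyisochroman-1-one
Product: 7 rac-5,8-bis(benzyloxy)-3-bromoisochroman-1-one
Conditions: (COBr)2 (1.2 equiv), DMF (cat.), CH2Cl2, −10 to 0 °C, N2 sweep; evaporation with toluene; used crude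
Reagents that add atoms: oxalyl bromide O=C(Br)C(=O)Br
Why: Vilsmeier-type activation, as used for anomeric hemiacetals and 3-hydroxyphthalides, replaces the lactol OH by bromide (equivalently, the open acyl bromide adds across its own aldehyde) and gives the racemic cyclic 1-bromoalkyl ester beside volatile by-products only.

**Step 5**
Reactants: 8 (S)-pent-4-en-2-ol; 9 4-(benzyloxy)-4-oxobutanoic acid (monobenzyl succinate)
Product: 10 benzyl (S)-pent-4-en-2-yl succinate
Conditions: DCC (1.1 equiv), DMAP (10 mol %), CH2Cl2, 0 °C to rt
Reagents that add atoms: none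
Why: Steglich esterification acylates the secondary alcohol at oxygen without touching the C–O bond of the carbinol carbon, so the (S) configuration bought with 8 is retained as C4' of the target.

**Step 6**
Reactants: 7 rac-5,8-bis(benzyloxy)-3-bromoisochroman-1-one; 10 benzyl (S)-pent-4-en-2-yl succinate
Product: 11 benzyl (2S)-5-[(3R)-5,8-bis(benzyloxy)-1-oxoisochroman-3-yl]pentan-2-yl succinate
Conditions: NiBr2·diglyme (10 mol %), chiral 2,2'-(propane-2,2-diyl)bis(4-benzyl-4,5-dihydrooxazole) (12 mol %, the enantiomer that gives (3R)-11), (EtO)3SiH (2 equiv), K3PO4·H2O (2 equiv), 10 (1.5 equiv), i-Pr2O/THF, 0 °C to rt, slow addition of 7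
Reagents that add atoms: none
Why: Proposed new method: a bis(oxazoline)-ligated nickel hydride formed from NiBr2·diglyme, (EtO)3SiH and K3PO4·H2O should insert the terminal C=C of 10 in the anti-Markovnikov sense to give the primary C1' alkylnickel, while a monovalent nickel species abstracts bromine from either enantiomer of 7 to give one and the same planar C3 alpha-acyloxy radical, which the chiral alkylnickel captures and trivalent nickel releases by C3–C1' reductive elimination. The closest known reaction type is the nickel/bis(oxazoline)-catalysed enantioconvergent coupling of racemic acyclic 1-bromoalkyl esters with terminal olefins and a hydrosilane to give esters of chiral dialkyl carbinols; new here is that the 1-bromoalkyl ester is endocyclic (a lactone with fixed E ester geometry that cannot chelate nickel through C1=O), an extension supported by the known enantioselective capture of cyclic alpha-oxy radicals by chiral nickel complexes in related C–C couplings. No ring is closed, and ring B passes through the step intact. The C3 configuration is set by the ligand alone (catalyst control, stereoconvergent because the configuration of 7 is erased at the radical stage), whereas C4', five bonds away, is a spectator that turns any (3S) product into a diastereomer removable by chromatography or crystallisation. The step needs linear regioselectivity (secured by the unhindered monosubstituted olefin), chemoselective halogen abstraction (the C3–Br bond weakened by O2 is the only reducible bond, while benzyl ethers, benzyl ester, succinate and lactone are inert to silane and nickel hydride at this temperature) and coupling faster than loss of HBr towards C4 (secured by the acyl group on O2, which disfavours ionisation, by the insoluble mild base, by the low temperature and by keeping 7 dilute).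

**Step 7**
Reactants: 11 benzyl (2S)-5-[(3R)-5,8-bis(benzyloxy)-1-oxoisochroman-3-yl]pentan-2-yl succinate
Product: 12 aspergimarin B, 4-{[(2S)-5-[(3R)-5,8-dihydroxy-1-oxoisochroman-3-yl]pentan-2-yl]oxy}-4-oxobutanoic acid
Conditions: H2 (1 atm), 10 % Pd/C, EtOAc/EtOH, rt; filtration under argon
Reagents that add atoms: none
Why: Catalytic hydrogenolysis cleaves only the three benzylic C–O bonds (two aryl benzyl ethers, one benzyl ester), whereas the lactone C3–O2 bond is homobenzylic and the C4'–O bond purely aliphatic, so both stereocentres and both remaining esters stay untouched.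

**Compound list**
1 | 2,5-dihydroxybenzoic acid (gentisic acid) | OC(=O)c1cc(O)ccc1O | starting material
2 | benzyl 2,5-bis(benzyloxy)benzoate | O=C(OCc1ccccc1)c1cc(OCc2ccccc2)ccc1OCc1ccccc1 | intermediate
3 | 2,5-bis(benzyloxy)benzoic acid | OC(=O)c1cc(OCc2ccccc2)ccc1OCc1ccccc1 | intermediate
4 | vinylene carbonate (1,3-dioxol-2-one) | O=C1OC=CO1 | starting material
5 | 5,8-bis(benzyloxy)-1H-isochromen-1-one | C1=Cc2c(OCc3ccccc3)ccc(OCc3ccccc3)c2C(=O)O1 | intermediate
6 | rac-5,8-bis(benzyloxy)-3-hydroxyisochroman-1-one | OC1Cc2c(OCc3ccccc3)ccc(OCc3ccccc3)c2C(=O)O1 | intermediate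
7 | rac-5,8-bis(benzyloxy)-3-bromoisochroman-1-one | BrC1Cc2c(OCc3ccccc3)ccc(OCc3ccccc3)c2C(=O)O1 | intermediate
8 | (S)-pent-4-en-2-ol | C[C@@H](CC=C)O | starting material
9 | 4-(benzyloxy)-4-oxobutanoic acid | OC(=O)CCC(=O)OCc1ccccc1 | starting material
10 | benzyl (S)-pent-4-en-2-yl succinate | C[C@@H](CC=C)OC(=O)CCC(=O)OCc1ccccc1 | intermediate
11 | benzyl (2S)-5-[(3R)-5,8-bis(benzyloxy)-1-oxoisochroman-3-yl]pentan-2-yl succinate | C[C@@H](CCC[C@@H]1Cc2c(OCc3ccccc3)ccc(OCc3ccccc3)c2C(=O)O1)OC(=O)CCC(=O)OCc1ccccc1 | intermediate
12 | aspergimarin B | C[C@@H](CCC[C@@H]1Cc2c(O)ccc(O)c2C(=O)O1)OC(=O)CCC(=O)O | target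

Total step count: 7
Longest linear sequence: 6 (steps 1, 2, 3, 4, 6, 7)

**Steps most likely to fail**

**Step 6.** The catalyst may discriminate the faces of the cyclic C3 radical poorly, since the lactone carbonyl cannot assist. Base-induced loss of HBr or simple hydrodebromination may also outrun the coupling. The fallback uses known chemistry, sets out from 5 and 10, and comes back at 11.
- Methanolysis of the enol lactone 5 (NaOMe, MeOH, 0 °C, AcOH quench) should give methyl 3,6-bis(benzyloxy)-2-(2-oxoethyl)benzoate F1.
- Hydroboration of 10 with Et2BH gives benzyl (S)-5-(diethylboranyl)pentan-2-yl succinate F2.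
- Boron–zinc exchange with Et2Zn (neat, 0 °C, volatiles removed in vacuo) gives bis[(4S)-4-{[4-(benzyloxy)-4-oxobutanoyl]oxy}pentyl]zinc F3.
- Catalytic asymmetric dialkylzinc addition of F3 to F1 forms the same C3–C1' bond under catalyst control. Conditions are Ti(OiPr)4 and (1S,2S)-N,N'-bis(trifluoromethanesulfonyl)cyclohexane-1,2-diamine (8 mol %) in toluene at −20 °C.
- The product is methyl 3,6-bis(benzyloxy)-2-[(2R,6S)-6-{[4-(benzyloxy)-4-oxobutanoyl]oxy}-2-hydroxyheptyl]benzoate F4, which lactonises (cat. TsOH, CH2Cl2) to 11.

**Step 4.** The product may lose HBr during formation or concentration and return to the enol lactone. The HBr released may also erode the benzyl ethers. The fallback sets out from 6 and comes back at 7.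
- Acetylation (Ac2O, pyridine, cat. DMAP, 0 °C) gives rac-5,8-bis(benzyloxy)-1-oxoisochroman-3-yl acetate F5, a storable acylal that can be purified.
- Halide exchange with Me3SiBr (CH2Cl2, 0 °C), as practised on anomeric acetates, delivers 7 just before use in a medium free of protic acid.

**Step 2.** C–H metalation may be sluggish at the ortho position squeezed between the carboxylate and a benzyloxy group. Protodecarboxylation of the acid or decomposition of vinylene carbonate may then take over. The fallback sets out from 1 and comes back at 6.
- Fischer esterification (MeOH, H2SO4) gives methyl 2,5-dihydroxybenzoate F6.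
- Selective allylation of the OH that is not hydrogen-bonded (allyl bromide, K2CO3, acetone) gives methyl 5-(allyloxy)-2-hydroxybenzoate F7.
- Aromatic Claisen rearrangement (N,N-diethylaniline, 190 °C) should favour migration to the position next to the ester and give methyl 2-allyl-3,6-dihydroxybenzoate F8.
- Benzylation (BnBr, K2CO3, DMF) gives methyl 2-allyl-3,6-bis(benzyloxy)benzoate F9.
- Lemieux–Johnson cleavage (cat. OsO4, NaIO4, THF/H2O) gives the aldehyde ester F1 described above.
- Saponification of F1 is assisted by the aldehyde hydrate (LiOH, THF/H2O, 0 °C, then cold acid) and leads to lactol 6.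

**Further compounds**
F1 | step 6 | methyl 3,6-bis(benzyloxy)-2-(2-oxoethyl)benzoate | COC(=O)c1c(CC=O)c(OCc2ccccc2)ccc1OCc1ccccc1
F2 | step 6 | benzyl (S)-5-(diethylboranyl)pentan-2-yl succinate | C[C@@H](CCCB(CC)CC)OC(=O)CCC(=O)OCc1ccccc1
F3 | step 6 | bis[(4S)-4-{[4-(benzyloxy)-4-oxobutanoyl]oxy}pentyl]zinc | C[C@@H](CCC[Zn]CCC[C@H](C)OC(=O)CCC(=O)OCc1ccccc1)OC(=O)CCC(=O)OCc1ccccc1
F4 | step 6 | methyl 3,6-bis(benzyloxy)-2-[(2R,6S)-6-{[4-(benzyloxy)-4-oxobutanoyl]oxy}-2-hydroxyheptyl]benzoate | C[C@@H](CCC[C@@H](O)Cc1c(OCc2ccccc2)ccc(OCc2ccccc2)c1C(=O)OC)OC(=O)CCC(=O)OCc1ccccc1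
F5 | step 4 | rac-5,8-bis(benzyloxy)-1-oxoisochroman-3-yl acetate | CC(=O)OC1Cc2c(OCc3ccccc3)ccc(OCc3ccccc3)c2C(=O)O1
F6 | step 2 | methyl 2,5-dihydroxybenzoate | COC(=O)c1cc(O)ccc1O
F7 | step 2 | methyl 5-(allyloxy)-2-hydroxybenzoate | COC(=O)c1cc(OCC=C)ccc1O
F8 | step 2 | methyl 2-allyl-3,6-dihydroxybenzoate | COC(=O)c1c(CC=C)c(O)ccc1O
F9 | step 2 | methyl 2-allyl-3,6-bis(benzyloxy)benzoate | COC(=O)c1c(CC=C)c(OCc2ccccc2)ccc1OCc1ccccc1
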